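**Retrosynthetic overview**
1. The target comes from its di-O-methyl ether. The two methyl ethers flanking the alkyl aryl ketone are removed last by chelation-controlled cleavage, and the anisyl methyl ether stays.
2. Key disconnection: the aryl C–CH2 bond. The ring carbon is used as an aryl-boron nucleophile and the alpha-carbon of 4-methoxyacetophenone as an enolonium (a2) synthon, the alpha-bromoketone. This joins two carbons that are both normally nucleophilic.
3. The aryl boronate comes from sterically controlled C–H borylation para to the acyl group of a 2,6-dimethoxyphenyl ketone, run in the same flask as the coupling.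
4. That ketone comes from C2-lithiation of 1,3-dimethoxybenzene and 4-methylpentanoyl chloride.
5. No ring is formed. Both benzene rings are bought intact.

Assumption: the target has no stereocentre and no stereogenic double bond, so it is achiral. No step needs stereocontrol, and all SMILES are complete without stereodescriptors.

**Step 1**
Reactants: 1 1,3-dimethoxybenzene; 2 4-methylpentanoyl chloride
Product: 4 1-(2,6-dimethoxyphenyl)-4-methylpentan-1-one, via 2,6-dimethoxyphenyllithium 3 (not isolated)
Conditions: n-BuLi (1.05 equiv), THF, 0 °C → rt, 2 h; cannulate into 2 (1.3 equiv), THF, −78 → 0 °C; aq NH4Cl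
Reagents that add atoms: 4-methylpentanoyl chloride 2, CC(C)CCC(=O)Cl; n-BuLi, [Li]CCCC (lithium in 3 only)
Why: Directed ortho-metalation, in which both methoxy groups steer n-BuLi to C2, followed by nucleophilic acyl substitution under inverse addition, which stops at the ketone because the di-ortho-substituted, twisted carbonyl of 4 resists a second addition; no stereocentre is formed.

**Step 2 (key step)**
Reactants: 4 1-(2,6-dimethoxyphenyl)-4-methylpentan-1-one; 5 bis(pinacolato)diboron; 6 2-bromo-1-(4-methoxyphenyl)ethan-1-one
Product: 8 1-{2,6-dimethoxy-4-[2-(4-methoxyphenyl)-2-oxoethyl]phenyl}-4-methylpentan-1-one, via aryl pinacol boronate 7 (not isolated)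
Conditions: [Ir(OMe)(cod)]2 (1.5 mol%), dtbpy (3 mol%), 5 (1.0 equiv), THF, 80 °C (sealed), 16 h; evaporate; then Pd(OAc)2 (3 mol%), P(1-naphthyl)3 (9 mol%), K3PO4 (3 equiv), H2O (5 equiv), THF, 6 (1.2 equiv, slow addition), 25 → 45 °C
Reagents that add atoms: 2-bromo-1-(4-methoxyphenyl)ethan-1-one 6, COc1ccc(C(=O)CBr)cc1; bis(pinacolato)diboron 5, CC1(C)OB(OC1(C)C)B1OC(C)(C)C(C)(C)O1 (boryl group in 7 only)
Why: Proposed new method: the bulky iridium tris(boryl) catalyst of the Ishiyama–Miyaura–Hartwig borylation attacks the only ring C–H of 4 without an ortho neighbour (para to the acyl group), and the crude boronate 7 then transfers its aryl group to the alpha-carbon of bromoketone 6, which acts as an enolonium (a2) equivalent, by oxidative addition of zerovalent palladium into the C–Br bond, boron-to-palladium transmetalation and reductive elimination from the aryl palladium enolate (the product-forming event of Buchwald–Hartwig ketone alpha-arylation), the closest known reaction types being one-pot borylation/Suzuki–Miyaura sequences and the Suzuki–Miyaura-type arylation of alpha-bromo esters, amides and ketones; no stereocentre is formed.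

**Step 3**
Reactants: 8 1-{2,6-dimethoxy-4-[2-(4-methoxyphenyl)-2-oxoethyl]phenyl}-4-methylpentan-1-one
Product: 10 1-{2,6-dihydroxy-4-[2-(4-methoxyphenyl)-2-oxoethyl]phenyl}-4-methylpentan-1-one (target), via bis(dichloroaluminium) aryloxide 9 (not isolated)
Conditions: AlCl3 (6 equiv), CH2Cl2, 0 → 40 °C, 6–12 h; then ice/1 M HCl
Reagents that add atoms: AlCl3, Cl[Al](Cl)Cl (aluminium and chlorine in 9 only; none of its atoms stay in 10)
Why: Chelation-controlled Lewis-acid ether cleavage, in which AlCl3 bridges the ketone oxygen and a flanking methoxy oxygen in a six-membered chelate, chloride removes the methyl group by SN2 and the event repeats on the other side, while the anisyl methoxy group has no neighbouring carbonyl and survives just as it does when 4-methoxyaryl ketones are made by AlCl3 Friedel–Crafts acylation in CH2Cl2; no stereocentre is involved.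

**Compound list**
1 | 1,3-dimethoxybenzene | COc1cccc(OC)c1 | starting material
2 | 4-methylpentanoyl chloride | CC(C)CCC(=O)Cl | starting material
3 | 2,6-dimethoxyphenyllithium | COc1cccc(OC)c1[Li] | intermediate
4 | 1-(2,6-dimethoxyphenyl)-4-methylpentan-1-one | COc1cccc(OC)c1C(=O)CCC(C)C | intermediate
5 | bis(pinacolato)diboron | CC1(C)OB(OC1(C)C)B1OC(C)(C)C(C)(C)O1 | starting material
6 | 2-bromo-1-(4-methoxyphenyl)ethan-1-one | COc1ccc(C(=O)CBr)cc1 | starting material
7 | 1-[2,6-dimethoxy-4-(4,4,5,5-tetramethyl-1,3,2-dioxaborolan-2-yl)phenyl]-4-methylpentan-1-one | COc1cc(B2OC(C)(C)C(C)(C)O2)cc(OC)c1C(=O)CCC(C)C | intermediate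
8 | 1-{2,6-dimethoxy-4-[2-(4-methoxyphenyl)-2-oxoethyl]phenyl}-4-methylpentan-1-one | COc1ccc(C(=O)Cc2cc(OC)c(C(=O)CCC(C)C)c(OC)c2)cc1 | intermediate
9 | 1-{2,6-bis[(dichloroalumanyl)oxy]-4-[2-(4-methoxyphenyl)-2-oxoethyl]phenyl}-4-methylpentan-1-one | COc1ccc(C(=O)Cc2cc(O[Al](Cl)Cl)c(C(=O)CCC(C)C)c(O[Al](Cl)Cl)c2)cc1 | intermediate
10 | 1-{2,6-dihydroxy-4-[2-(4-methoxyphenyl)-2-oxoethyl]phenyl}-4-methylpentan-1-one (CNP0142242.0) | COc1ccc(C(=O)Cc2cc(O)c(C(=O)CCC(C)C)c(O)c2)cc1 | target

**Total step count:** 3. **Longest linear sequence:** 3 (1 → 4 → 8 → 10).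

**Steps most likely to fail**

**Step 2, highest risk.**
- Bromoketone 6 is sensitive to base.
- The CH2 group of product 8 is acidic and could be alkylated by 6.
- The palladium enolate may be protonated to give 4-methoxyacetophenone.
- Residual boron hydride from the borylation can reduce 6.

Slow addition of 6, a bulky non-nucleophilic phosphine and evaporation before the coupling are meant to limit these.

The fallback sets out from 7 and comes back at 8. Boronate 7 is isolated by filtration through silica. It is coupled under the same palladium/bulky-phosphine system with purchased 2-bromo-N-methoxy-N-methylacetamide. This is an alpha-bromo amide of the firmly established substrate class, and its product is far less acidic. The coupling gives 2-[3,5-dimethoxy-4-(4-methylpentanoyl)phenyl]-N-methoxy-N-methylacetamide F2. Treating F2 with 4-methoxyphenylmagnesium bromide (2.5 equiv, THF, −20 → 0 °C) gives 8 by acyl substitution at the Weinreb amide. The di-ortho-substituted ketone is too hindered to add the Grignard reagent.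

**Step 3.** The reaction may stall at the monomethyl ether, or forcing it may start to cleave the anisyl ether.

The fallback sets out from 4 and comes back at 10.
- Ketone 4 carries no other ether, so it is fully demethylated with BBr3 (CH2Cl2, −78 °C → rt) to 1-(2,6-dihydroxyphenyl)-4-methylpentan-1-one F3.
- F3 is protected with MOMCl and NaH in DMF as 1-[2,6-bis(methoxymethoxy)phenyl]-4-methylpentan-1-one F4.
- F4 is borylated with 5 as in step 2 to 1-[2,6-bis(methoxymethoxy)-4-(4,4,5,5-tetramethyl-1,3,2-dioxaborolan-2-yl)phenyl]-4-methylpentan-1-one F5.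
- F5 is coupled with 6 to give 1-{2,6-bis(methoxymethoxy)-4-[2-(4-methoxyphenyl)-2-oxoethyl]phenyl}-4-methylpentan-1-one F6.
- HCl in MeOH at 50 °C then releases 10 without touching any aryl methyl ether.

**Step 1.** The aryllithium may deprotonate the acid chloride to a ketene or enolise the product, which lowers the yield.

The fallback sets out from 3 and comes back at 4. Aryllithium 3 is added to purchased 4-methylpentanal (THF, −78 °C) to give racemic 1-(2,6-dimethoxyphenyl)-4-methylpentan-1-ol F1. F1 is oxidised with Dess–Martin periodinane (CH2Cl2, rt) to 4, which removes its transient stereocentre.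

**Further compounds**
F1 | step 1 | 1-(2,6-dimethoxyphenyl)-4-methylpentan-1-ol (racemic) | COc1cccc(OC)c1C(O)CCC(C)C
F2 | step 2 | 2-[3,5-dimethoxy-4-(4-methylpentanoyl)phenyl]-N-methoxy-N-methylacetamide | COc1cc(CC(=O)N(C)OC)cc(OC)c1C(=O)CCC(C)C
F3 | step 3 | 1-(2,6-dihydroxyphenyl)-4-methylpentan-1-one | CC(C)CCC(=O)c1c(O)cccc1O
F4 | step 3 | 1-[2,6-bis(methoxymethoxy)phenyl]-4-methylpentan-1-one | COCOc1cccc(OCOC)c1C(=O)CCC(C)C
F5 | step 3 | 1-[2,6-bis(methoxymethoxy)-4-(4,4,5,5-tetramethyl-1,3,2-dioxaborolan-2-yl)phenyl]-4-methylpentan-1-one | COCOc1cc(B2OC(C)(C)C(C)(C)O2)cc(OCOC)c1C(=O)CCC(C)C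
F6 | step 3 | 1-{2,6-bis(methoxymethoxy)-4-[2-(4-methoxyphenyl)-2-oxoethyl]phenyl}-4-methylpentan-1-one | COCOc1cc(CC(=O)c2ccc(OC)cc2)cc(OCOC)c1C(=O)CCC(C)C
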